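Assumptions: natural (R)-(–)-linalool (≥97% ee) and (8-bromooctyl)benzene are taken as commercial. Bicycle numbering is O1, C2(=O), C3, C3a, O4, C5, C6, C6a.

## Retrosynthetic overview
1. Side chain: cut the decyl chain between C2' and C3'. This gives vinyl bicycle 7 and (8-bromooctyl)benzene 8, joined last by hydroboration and alkyl–alkyl Suzuki coupling.
2. Both rings of 7 form in one electrolysis from the C2-symmetric divinyl diol 6 and CO. O4–C3a closes the THF first, then C3–C2 (CO insertion) and C2–O1 close the lactone.
3. Diol 6 comes from trans-cyclopentenediol 4 by C=C cleavage and double methylenation. The carbocycle is only a temporary template for relaying stereochemistry.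
4. Diol 4 comes from enone 3 by methyl addition on the alkoxide face. Enone 3 comes from (R)-linalool 1 by RCM and electrochemical allylic oxidation, so the linalool carbinol is the only bought stereocentre.

## Route

**Step 1**
Reactants: 1, (R)-(–)-linalool
Product: 2, (R)-1-methylcyclopent-2-en-1-ol
Conditions: Hoveyda–Grubbs II (0.5 mol %), CH2Cl2, 40 °C, open to bubbler (– isobutene)
Reagents that add atoms: none
Why: Ring-closing metathesis of the 1,6-diene closes the five-membered ring irreversibly because isobutene escapes, and the bought carbinol stereocentre is not touched.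

**Step 2**
Reactants: 2
Product: 3, (R)-4-hydroxy-4-methylcyclopent-2-en-1-one
Conditions: RVC(+)/Ni(–), undivided cell, Cl4NHPI (20 mol %), pyridine (2 equiv), t-BuOOH (1.5 equiv), LiClO4 (0.1 M), acetone, constant current, rt
Reagents that add atoms: tert-butyl hydroperoxide, CC(C)(C)OO (supplies the oxygen)
Why: In this N-oxyl-mediated electrochemical allylic C–H oxidation the anodically formed N-oxyl abstracts H from the only allylic CH2, the allyl radical is peroxidised at its unhindered end and collapses to the enone, which installs the oxygen that later becomes a carbinol OH of diol 6 (one of these two homotopic hydroxyls closes the ether).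

**Step 3**
Reactants: 3
Product: 4, (1R,3R)-1,3-dimethylcyclopent-4-ene-1,3-diol (trans, C2-symmetric)
Conditions: MeLi (1.0 equiv), THF, –78 °C; then MeLi/CeCl3 (1.5 equiv), –78 °C; aq NH4Cl
Reagents that add atoms: methyllithium, [Li]C
Why: In this organocerium 1,2-addition the pre-formed tertiary alkoxide binds cerium and delivers CH3 to its own face, which is also anti to the larger C4 methyl and is the face preferred by 4-alkoxy-4-alkyl enones, so the new carbinol forms trans, and the minor cis (meso) diol is removed by chromatography.

**Step 4**
Reactants: 4
Product: 5, (2R,4R)-2,4-dihydroxy-2,4-dimethylpentanedial (used crude, partly as lactol)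
Conditions: O3, pyridine (3 equiv), CH2Cl2, –78 °C
Reagents that add atoms: ozone, [O-][O+]=O
Why: Reductive ozonolysis with pyridine gives the aldehydes directly without a peroxidic work-up, which suppresses anomalous allylic-alcohol fragmentation, and both quaternary stereocentres are untouched.

**Step 5**
Reactants: 5
Product: 6, (3R,5R)-3,5-dimethylhepta-1,6-diene-3,5-diol
Conditions: Ph3PCH3Br (6 equiv), KHMDS (5.8 equiv), THF, –78 °C to rt
Reagents that add atoms: methyltriphenylphosphonium bromide, C[P+](c1ccccc1)(c1ccccc1)c1ccccc1.[Br-]
Why: Double Wittig methylenation with excess ylide works on free α-hydroxy aldehydes and lactols as it does on sugar lactols, and there is no α-hydrogen to epimerise.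

**Step 6**
Reactants: 6
Product: 7, (3aR,5R,6aR)-5-ethenyl-5,6a-dimethyltetrahydrofuro[3,2-b]furan-2(3H)-one
Conditions: divided cell, graphite felt(+)/Pt(–); Pd(OAc)2 (10 mol %), 1,4-benzoquinone (20 mol %), NaOAc (3 equiv), LiCl (1 equiv), n-Bu4NBF4 (0.1 M), AcOH/MeCN 1:3, CO (1 atm), 1 mA cm–2, 2.3 F mol–1, 25 °C
Reagents that add atoms: carbon monoxide, [C-]#[O+]
Why: Proposed new method: an anodically driven Pd(II) oxycarbonylative bicyclisation, in which one tertiary OH adds 5-exo to the Pd-bound vinyl group on the other carbinol carbon (O4–C3a), CO inserts into the CH2–Pd bond (C3–C2) and the acyl-Pd is captured by the neighbouring tertiary OH (C2–O1); only the reversible oxypalladation adduct with CH2Pd cis to that OH can lactonise, so C3a is fixed as (R) by cis-fusion, while C2 symmetry makes the two OH/vinyl pairs homotopic so a single product forms with vinyl endo and the two methyls cis; Pd(0) is returned to Pd(II) by catalytic benzoquinone, which is regenerated from hydroquinone at about +0.6 V, well below the oxidation potential of alkene, alcohol or CO, and the divided cell prevents Pd plating; the closest known reactions are the PdCl2/CuCl2/CO oxycarbonylation of 4-ene-1,3-diols and quinone-mediated electrochemical Wacker and oxidative carbonylation chemistry.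

**Step 7**
Reactants: 7; 8, (8-bromooctyl)benzene
Product: 9, plakortolide ether, (3aR,5S,6aR)-5,6a-dimethyl-5-(10-phenyldecyl)tetrahydrofuro[3,2-b]furan-2(3H)-one
Conditions: 9-BBN (1.3 equiv), THF, rt; then 8, Pd(OAc)2 (4 mol %), PCy3 (8 mol %), K3PO4·H2O, THF, rt
Reagents that add atoms: (8-bromooctyl)benzene, BrCCCCCCCCc1ccccc1
Why: Anti-Markovnikov hydroboration followed by B-alkyl Suzuki–Miyaura alkyl–alkyl coupling joins CH2CH2 to (CH2)8Ph under conditions the lactone tolerates, and no stereocentre is touched (the C5 descriptor changes from R to S only through CIP priorities).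

## Compound list
1 | (R)-(–)-linalool | C=C[C@](C)(O)CCC=C(C)C | starting material
2 | (R)-1-methylcyclopent-2-en-1-ol | C[C@]1(O)C=CCC1 | intermediate
3 | (R)-4-hydroxy-4-methylcyclopent-2-en-1-one | C[C@]1(O)C=CC(=O)C1 | intermediate
4 | (1R,3R)-1,3-dimethylcyclopent-4-ene-1,3-diol | C[C@]1(O)C=C[C@](C)(O)C1 | intermediate
5 | (2R,4R)-2,4-dihydroxy-2,4-dimethylpentanedial | O=C[C@](C)(O)C[C@@](C)(O)C=O | intermediate
6 | (3R,5R)-3,5-dimethylhepta-1,6-diene-3,5-diol | C=C[C@](C)(O)C[C@@](C)(O)C=C | intermediate
7 | (3aR,5R,6aR)-5-ethenyl-5,6a-dimethyltetrahydrofuro[3,2-b]furan-2(3H)-one | C[C@]1(C=C)C[C@@]2(C)OC(=O)C[C@H]2O1 | intermediate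
8 | (8-bromooctyl)benzene | BrCCCCCCCCc1ccccc1 | starting material
9 | plakortolide ether | C[C@]1(CCCCCCCCCCc2ccccc2)C[C@@]2(C)OC(=O)C[C@H]2O1 | target

## Step count
Total steps: 7. Longest linear sequence: 7.

## Steps most likely to fail
1. **Step 6 (new electrolysis).** The risks are Pd black forming under CO, slow Pd(0)/quinone turnover and ionisation of the bis-allylic diol.
   Fallback (known chemistry): drop the carbonylation. Cross-metathesis of 6 with methyl acrylate (1 equiv, Hoveyda–Grubbs II; the vinyl groups are homotopic) gives the mono-enoate. DBU then triggers 5-exo oxa-Michael addition and lactonisation to the same 7, at the cost of one extra step.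
2. **Step 3 (facial selectivity).** The risk is that too much cis (meso) diol forms.
   Fallback: force delivery through a temporary silicon tether.
   - Silylate 3 with BrCH2SiMe2Cl.
   - Run a SmI2 intramolecular Barbier reaction, in which the carbon can only reach the ketone from the oxygen face.
   - Carry out Tamao–Fleming oxidation to CH2OH.
   - Tosylate the primary alcohol and reduce with LiEt3BH to CH3.
3. **Step 5, together with the sensitive dialdehyde 5.** The risk is decomposition under strongly basic ylide.
   Fallback: bypass the diene.
   - Treat crude 5 with Ph3P=CHCO2Bn (2.2 equiv) and then DBU. This gives the symmetric bis-enoate, which is desymmetrised by oxa-Michael addition and lactonisation.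
   - H2, Pd/C gives the C5-propanoic acid.
   - Mixed Kolbe electrolysis with excess 9-phenylnonanoic acid (Pt electrodes, MeOH, partial neutralisation) gives 9 in the same number of steps.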